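**Plan**
- Numbering follows labdane (decalin C-1 to C-10, side chain C-11 to C-15). The retrosynthesis keeps the glyceride intact and cuts C-9–C-11 (alkylzinc + enol triflate), takes the enol triflate back to a C-9 ketone, then cuts the ring B bond C-7–C-8 and the ring-fusion bond C-5–C-10 together to an acyclic keto-enal.
- Enabling feature: C-9 lies between C-8 and C-10, so a C-9 ketone makes them the α/α′ carbons of a 1,3-bis-nucleophile. This matches C-5/C-7, the β-carbon and carbonyl carbon of an enal, as a 1,3-bis-electrophile. The tetrasubstituted C-8=C-9 alkene is the enol triflate of the same ketone.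
- Forward: the chain is built from 2,2-dimethylpent-4-enal (C-4 with its two methyls), a two-carbon Wittig salt and pentan-3-one. One amine-catalysed Michael/aldol cascade closes ring A (C-5–C-10) and then ring B (C-7–C-8). Reductive triflation, Negishi coupling with a zinc reagent that already carries the glyceride, and PMB removal follow.
- Stereochemistry: C-5 from the chiral amine (iminium face shielding); C-10 relative to C-5 from a chair transition state (trans fusion); C-13 from (R)-monomethyl 3-methylglutarate; glycerol C-2 from (S)-solketal.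

Key step: step 6

Remark: the decalin has the enantio (ent-labdane) configuration (5R,10R), so chiral-pool decalins of the normal series cannot serve and the core is made by asymmetric catalysis.
Remark: the sense of induction in step 6 is assigned from the face-shielding model of diarylprolinol silyl ethers (the antipodal amine would be used if it proved opposite); (R)-monomethyl 3-methylglutarate and (S)-solketal are taken as commercial in high enantiomeric purity.

**Route**

Step 1
Reactants: 1 2,2-dimethylpent-4-enal; 2 (1,3-dioxolan-2-ylmethyl)triphenylphosphonium bromide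
Product: 4 2-(3,3-dimethylhexa-1,5-dien-1-yl)-1,3-dioxolane (E/Z mixture), via phosphorus ylide 3 (not isolated)
Conditions: KOtBu, THF, 0 °C to rt
Reagents that add atoms: none
Why: Wittig olefination of the non-enolisable aldehyde adds C-6/C-7 as a base-stable masked enal, and the alkene geometry does not matter because the later hydrolysis should equilibrate to the E-enal.

Step 2
Reactants: 4 2-(3,3-dimethylhexa-1,5-dien-1-yl)-1,3-dioxolane
Product: 6 6-(1,3-dioxolan-2-yl)-4,4-dimethylhex-5-en-1-ol, via alkylborane 5 (not isolated)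
Conditions: 9-BBN, THF, 0 °C to rt; then NaOH, H2O2, 0 °C
Reagents that add atoms: hydrogen peroxide OO
Why: Hydroboration–oxidation with the bulky borane should take the monosubstituted terminal alkene anti-Markovnikov and leave the 1,2-disubstituted alkene next to the quaternary carbon untouched.

Step 3
Reactants: 6 6-(1,3-dioxolan-2-yl)-4,4-dimethylhex-5-en-1-ol
Product: 7 2-(6-iodo-3,3-dimethylhex-1-en-1-yl)-1,3-dioxolane
Conditions: PPh3, I2, imidazole, CH2Cl2, 0 °C
Reagents that add atoms: iodine II
Why: Appel iodination converts the primary alcohol to the iodide under imidazole-buffered conditions that the acetal should tolerate.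

Step 4
Reactants: 7 2-(6-iodo-3,3-dimethylhex-1-en-1-yl)-1,3-dioxolane; 8 pentan-3-one (threefold excess)
Product: 10 10-(1,3-dioxolan-2-yl)-4,8,8-trimethyldec-9-en-3-one (racemic at C-4), via lithium enolate 9 (not isolated)
Conditions: LiN(i-Pr)2, THF, −78 °C; then 7, DMPU, −78 to 0 °C
Reagents that add atoms: none
Why: SN2 enolate alkylation of the symmetrical ketone (one possible enolate) with the unhindered primary iodide joins C-1 to C-10, and the new stereocentre need not be controlled because it is enolised in step 6.

Step 5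
Reactants: 10 10-(1,3-dioxolan-2-yl)-4,8,8-trimethyldec-9-en-3-one
Product: 11 (2E)-4,4,8-trimethyl-9-oxoundec-2-enal (racemic at C-8)
Conditions: pyridinium p-toluenesulfonate (cat.), acetone/H2O, 40 °C
Reagents that add atoms: water O
Why: Mild acetal hydrolysis unmasks the aldehyde, and acid-catalysed equilibration should drive the enal with its β-tert-alkyl group to the E isomer while the ketone is unaffected.

Step 6
Reactants: 11 (2E)-4,4,8-trimethyl-9-oxoundec-2-enal
Product: 14 (4aR,8aR)-2,5,5,8a-tetramethyl-4a,5,6,7,8,8a-hexahydronaphthalen-1(4H)-one, via Michael adduct 12 (not isolated), via aldol 13 (not isolated)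
Conditions: (R)-2-[diphenyl(trimethylsilyloxy)methyl]pyrrolidine (20 mol%), 4-nitrobenzoic acid (20 mol%), toluene, 0 °C to rt; then TsOH·H2O (20 mol%), 50 °C
Reagents that add atoms: none
Why: Proposed new method: the hindered secondary amine should condense only with the enal to give an E-iminium ion, whose β-carbon C-5 is attacked through C-10 by the more substituted enol of the C-9 ketone, after which the other α-carbon C-8 adds to C-7 (as aldehyde or iminium) and water is lost, so one ketone acts as a 1,3-bis-nucleophile toward the enal as 1,3-bis-electrophile; the closest known reaction types are the secondary-amine-catalysed Michael/aldol-condensation annulation of enals with β-keto esters and the amine-catalysed intramolecular Michael cyclisation of carbonyl-tethered enals and enones. Ring A closes 6-exo-trig (enol-exo) through C-5–C-10, and ring B closes 6-(enolexo)-exo-trig through C-7–C-8 followed by dehydration. C-5 is set by the catalyst, whose diphenyl(silyloxy)methyl group shields one face of the s-trans E-iminium ion so that the (R)-amine should give (5R); C-10 is set relative to C-5 by a chair transition state of ring A with the iminium-bearing chain at C-5 and the enol carbon C-9 both equatorial and the C-10 methyl axial, which leads to the trans ring fusion. The step needs enolisation toward C-10 and not C-8, and 1,4- over 1,2-addition: attack through C-8 would need an eight-membered ring, the quaternary C-4 leaves the enal without γ-hydrogens so no dienamine can form, and the gem-dimethyl group at C-4 favours the folded conformer. The main threat is a racemic acid-catalysed background cyclisation, which the low temperature and absence of base should limit.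

Step 7
Reactants: 14 (4aR,8aR)-2,5,5,8a-tetramethyl-4a,5,6,7,8,8a-hexahydronaphthalen-1(4H)-one
Product: 16 (4aR,8aR)-2,5,5,8a-tetramethyl-3,4,4a,5,6,7,8,8a-octahydronaphthalen-1-yl trifluoromethanesulfonate, via lithium enolate 15 (not isolated)
Conditions: LiBH(s-Bu)3 (L-Selectride), THF, −78 °C; then PhNTf2, −78 to 0 °C
Reagents that add atoms: N-phenylbis(trifluoromethanesulfonimide) O=S(=O)(N(c1ccccc1)S(=O)(=O)C(F)(F)F)C(F)(F)F
Why: Conjugate reduction of the β-unsubstituted enone (1,2-attack is blocked by the quaternary C-10) should give the tetrasubstituted enolate regiospecifically, and its O-sulfonylation in the same flask (reductive enol triflation) fixes the C-8=C-9 double bond without touching a stereocentre.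

Step 8
Reactants: 17 (3R)-5-methoxy-3-methyl-5-oxopentanoic acid
Product: 19 (4R)-4-methyloxan-2-one, via hydroxy ester 18 (not isolated)
Conditions: BH3·SMe2, THF, 0 °C to rt; aqueous work-up; then TsOH·H2O (cat.), toluene, 40 °C
Reagents that add atoms: none
Why: Chemoselective borane reduction of the carboxylic acid beside the methyl ester, then lactonisation, turns the two arms into an acyl end (C-15) and an O-alkyl end (C-11) without touching the C-13 stereocentre.

Step 9
Reactants: 19 (4R)-4-methyloxan-2-one
Product: 21 (3S)-5-iodo-3-methylpentanoic acid, via silyl ester 20 (not isolated)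
Conditions: Me3SiI, CH2Cl2, rt to 40 °C; then H2O
Reagents that add atoms: iodotrimethylsilane C[Si](C)(C)I
Why: Lactone O-alkyl cleavage (carbonyl silylation, then SN2 attack of iodide at the primary CH2–O carbon) gives the ω-iodo silyl ester, which hydrolyses on work-up; the descriptor changes to S only through the priority rules.

Step 10
Reactants: 22 [(4S)-2,2-dimethyl-1,3-dioxolan-4-yl]methanol ((S)-solketal)
Product: 23 (4S)-4-{[(4-methoxybenzyl)oxy]methyl}-2,2-dimethyl-1,3-dioxolane
Conditions: NaH, 4-methoxybenzyl chloride, Bu4NI (cat.), DMF, 0 °C to rt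
Reagents that add atoms: 4-methoxybenzyl chloride COc1ccc(CCl)cc1
Why: Williamson etherification protects the sn-3 hydroxyl as a PMB ether that can later be removed oxidatively under neutral conditions.

Step 11
Reactants: 23 (4S)-4-{[(4-methoxybenzyl)oxy]methyl}-2,2-dimethyl-1,3-dioxolane
Product: 24 (2R)-3-[(4-methoxybenzyl)oxy]propane-1,2-diol
Conditions: AcOH/H2O (4:1), 40 °C
Reagents that add atoms: none
Why: Mild acid hydrolysis removes the acetonide, and the PMB ether and the stereocentre should be unaffected.

Step 12
Reactants: 24 (2R)-3-[(4-methoxybenzyl)oxy]propane-1,2-diol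
Product: 25 (2S)-2-hydroxy-3-[(4-methoxybenzyl)oxy]propyl acetate
Conditions: AcCl (1.05 equiv), 2,4,6-collidine, CH2Cl2, −78 °C
Reagents that add atoms: acetyl chloride CC(=O)Cl
Why: Kinetically controlled acylation with a hindered pyridine base at low temperature should acetylate the primary hydroxyl selectively over the secondary one.

Step 13
Reactants: 25 (2S)-2-hydroxy-3-[(4-methoxybenzyl)oxy]propyl acetate; 21 (3S)-5-iodo-3-methylpentanoic acid
Product: 26 (2S)-1-(acetyloxy)-3-[(4-methoxybenzyl)oxy]propan-2-yl (3S)-5-iodo-3-methylpentanoate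
Conditions: N-(3-dimethylaminopropyl)-N′-ethylcarbodiimide hydrochloride (EDC·HCl), DMAP (cat.), CH2Cl2, 0 °C to rt
Reagents that add atoms: none
Why: Steglich esterification acylates the secondary hydroxyl at low temperature and short reaction time, which should keep the acetate from migrating and leave the primary iodide intact.

Step 14
Reactants: 26 (2S)-1-(acetyloxy)-3-[(4-methoxybenzyl)oxy]propan-2-yl (3S)-5-iodo-3-methylpentanoate (1.5 equiv); 16 (4aR,8aR)-2,5,5,8a-tetramethyl-3,4,4a,5,6,7,8,8a-octahydronaphthalen-1-yl trifluoromethanesulfonate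
Product: 28 (2S)-1-(acetyloxy)-3-[(4-methoxybenzyl)oxy]propan-2-yl (3R)-3-methyl-5-[(4aR,8aR)-2,5,5,8a-tetramethyl-3,4,4a,5,6,7,8,8a-octahydronaphthalen-1-yl]pentanoate, via alkylzinc iodide 27 (not isolated)
Conditions: Zn dust (activated with BrCH2CH2Br and Me3SiCl), LiCl, THF, 40 °C; then 16, Pd(OAc)2 (5 mol%), SPhos (10 mol%), THF/NMP, 50 °C
Reagents that add atoms: none
Why: Negishi sp2–sp3 coupling: zinc inserts into the primary C–I bond without touching the esters or the PMB ether, the alkylzinc transmetalates to the alkenylpalladium species from oxidative addition of the triflate, and the bulky electron-rich phosphine should favour reductive elimination over β-hydride elimination, so the C-9–C-11 bond forms with the alkene fixed at C-8=C-9.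

Step 15
Reactants: 28 (2S)-1-(acetyloxy)-3-[(4-methoxybenzyl)oxy]propan-2-yl (3R)-3-methyl-5-[(4aR,8aR)-2,5,5,8a-tetramethyl-3,4,4a,5,6,7,8,8a-octahydronaphthalen-1-yl]pentanoate
Product: 29 (2S)-1-(acetyloxy)-3-hydroxypropan-2-yl (3R)-3-methyl-5-[(4aR,8aR)-2,5,5,8a-tetramethyl-3,4,4a,5,6,7,8,8a-octahydronaphthalen-1-yl]pentanoate
Conditions: DDQ, CH2Cl2/pH 7 phosphate buffer, 0 °C; chromatography on boric-acid-treated silica
Reagents that add atoms: none
Why: Oxidative PMB ether cleavage by DDQ runs under neutral buffered conditions at 0 °C, which should avoid the acyl migration that acid or base would cause in a 1,2-diacylglycerol and leave the tetrasubstituted alkene and both esters intact.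

**Compound list**
1 | 2,2-dimethylpent-4-enal | C=CCC(C)(C)C=O | starting material
2 | (1,3-dioxolan-2-ylmethyl)triphenylphosphonium bromide | [Br-].C1COC(C[P+](c2ccccc2)(c2ccccc2)c2ccccc2)O1 | starting material
3 | (1,3-dioxolan-2-ylmethylidene)triphenylphosphorane | C1COC(C=P(c2ccccc2)(c2ccccc2)c2ccccc2)O1 | intermediate
4 | 2-(3,3-dimethylhexa-1,5-dien-1-yl)-1,3-dioxolane (E/Z mixture) | C=CCC(C)(C)C=CC1OCCO1 | intermediate
5 | 9-[6-(1,3-dioxolan-2-yl)-4,4-dimethylhex-5-en-1-yl]-9-borabicyclo[3.3.1]nonane | C1CC2CCCC(C1)B2CCCC(C)(C)C=CC1OCCO1 | intermediate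
6 | 6-(1,3-dioxolan-2-yl)-4,4-dimethylhex-5-en-1-ol | OCCCC(C)(C)C=CC1OCCO1 | intermediate
7 | 2-(6-iodo-3,3-dimethylhex-1-en-1-yl)-1,3-dioxolane | ICCCC(C)(C)C=CC1OCCO1 | intermediate
8 | pentan-3-one | CCC(=O)CC | starting material
9 | lithium pent-2-en-3-olate | [Li+].CC=C([O-])CC | intermediate
10 | 10-(1,3-dioxolan-2-yl)-4,8,8-trimethyldec-9-en-3-one (racemic at C-4) | CCC(=O)C(C)CCCC(C)(C)C=CC1OCCO1 | intermediate
11 | (2E)-4,4,8-trimethyl-9-oxoundec-2-enal (racemic at C-8) | CCC(=O)C(C)CCCC(C)(C)/C=C/C=O | intermediate
12 | 2-[(1R,2R)-2,6,6-trimethyl-2-propanoylcyclohexyl]acetaldehyde | O=CC[C@@H]1C(C)(C)CCC[C@@]1(C)C(=O)CC | intermediate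
13 | (4aR,8aR)-3-hydroxy-2,5,5,8a-tetramethyloctahydronaphthalen-1(2H)-one (epimers at C-2 and C-3) | O=C1C(C)C(O)C[C@@H]2C(C)(C)CCC[C@@]12C | intermediate
14 | (4aR,8aR)-2,5,5,8a-tetramethyl-4a,5,6,7,8,8a-hexahydronaphthalen-1(4H)-one | O=C1C(C)=CC[C@@H]2C(C)(C)CCC[C@@]12C | intermediate
15 | lithium (4aR,8aR)-2,5,5,8a-tetramethyl-3,4,4a,5,6,7,8,8a-octahydronaphthalen-1-olate | [Li+].[O-]C1=C(C)CC[C@@H]2C(C)(C)CCC[C@@]12C | intermediate
16 | (4aR,8aR)-2,5,5,8a-tetramethyl-3,4,4a,5,6,7,8,8a-octahydronaphthalen-1-yl trifluoromethanesulfonate | O=S(=O)(OC1=C(C)CC[C@@H]2C(C)(C)CCC[C@@]12C)C(F)(F)F | intermediate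
17 | (3R)-5-methoxy-3-methyl-5-oxopentanoic acid | COC(=O)C[C@H](C)CC(=O)O | starting material
18 | methyl (3R)-5-hydroxy-3-methylpentanoate | COC(=O)C[C@H](C)CCO | intermediate
19 | (4R)-4-methyloxan-2-one | O=C1C[C@H](C)CCO1 | intermediate
20 | trimethylsilyl (3S)-5-iodo-3-methylpentanoate | C[Si](C)(C)OC(=O)C[C@H](C)CCI | intermediate
21 | (3S)-5-iodo-3-methylpentanoic acid | OC(=O)C[C@H](C)CCI | intermediate
22 | [(4S)-2,2-dimethyl-1,3-dioxolan-4-yl]methanol | CC1(C)OC[C@H](CO)O1 | starting material
23 | (4S)-4-{[(4-methoxybenzyl)oxy]methyl}-2,2-dimethyl-1,3-dioxolane | CC1(C)OC[C@H](COCc2ccc(OC)cc2)O1 | intermediate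
24 | (2R)-3-[(4-methoxybenzyl)oxy]propane-1,2-diol | OC[C@H](COCc1ccc(OC)cc1)O | intermediate
25 | (2S)-2-hydroxy-3-[(4-methoxybenzyl)oxy]propyl acetate | CC(=O)OC[C@H](COCc1ccc(OC)cc1)O | intermediate
26 | (2S)-1-(acetyloxy)-3-[(4-methoxybenzyl)oxy]propan-2-yl (3S)-5-iodo-3-methylpentanoate | CC(=O)OC[C@H](COCc1ccc(OC)cc1)OC(=O)C[C@H](C)CCI | intermediate
27 | {(3S)-5-[(2S)-1-(acetyloxy)-3-[(4-methoxybenzyl)oxy]propan-2-yl]oxy-3-methyl-5-oxopentyl}zinc iodide | CC(=O)OC[C@H](COCc1ccc(OC)cc1)OC(=O)C[C@H](C)CC[Zn]I | intermediate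
28 | (2S)-1-(acetyloxy)-3-[(4-methoxybenzyl)oxy]propan-2-yl (3R)-3-methyl-5-[(4aR,8aR)-2,5,5,8a-tetramethyl-3,4,4a,5,6,7,8,8a-octahydronaphthalen-1-yl]pentanoate | CC(=O)OC[C@H](COCc1ccc(OC)cc1)OC(=O)C[C@H](C)CCC1=C(C)CC[C@@H]2C(C)(C)CCC[C@@]12C | intermediate
29 | (2S)-1-(acetyloxy)-3-hydroxypropan-2-yl (3R)-3-methyl-5-[(4aR,8aR)-2,5,5,8a-tetramethyl-3,4,4a,5,6,7,8,8a-octahydronaphthalen-1-yl]pentanoate | CC(=O)OC[C@H](CO)OC(=O)C[C@H](C)CCC1=C(C)CC[C@@H]2C(C)(C)CCC[C@@]12C | target

**Totals and risks**

Total step count: 15. Longest linear sequence: 9 steps (steps 1–7, 14 and 15).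

Steps most likely to fail:

Step 6 (Proposed new method). The unactivated ketone enol may add too slowly to the iminium ion, so that an uncatalysed racemic cyclisation or closure through the cis-fused chair erodes enantiomeric and diastereomeric purity. The fallback gives up catalyst control and sets out from 11. A classical base-mediated intramolecular Michael/aldol condensation (KOH, MeOH, rt to 60 °C; Robinson-type α,α′-annulation of a ketone onto an enal) should give the racemic trans-fused enone, rac-(4aR,8aR)-2,5,5,8a-tetramethyl-4a,5,6,7,8,8a-hexahydronaphthalen-1(4H)-one F1. Its enantiomers would be separated by preparative chromatography on a chiral stationary phase. The (4aR,8aR) enantiomer is 14, where the route is rejoined.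

Step 14. Transmetalation and reductive elimination at the tetrasubstituted alkenylpalladium centre next to the quaternary C-10 may be slow, so that protodezincation and β-hydride elimination consume the zinc reagent and the triflate is merely reduced. The fallback changes the nucleophile to a boron ate complex and sets out from lactone 19.
- Opening with PhSeNa (from PhSeSePh and NaBH4, DMF, 110 °C) gives (3S)-3-methyl-5-(phenylselanyl)pentanoic acid F2.
- Oxidation with H2O2 and syn-elimination of the selenoxide gives (3S)-3-methylpent-4-enoic acid F3.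
- Steglich esterification with 25 gives (2S)-1-(acetyloxy)-3-[(4-methoxybenzyl)oxy]propan-2-yl (3S)-3-methylpent-4-enoate F4.
- Hydroboration with 9-BBN gives (2S)-1-(acetyloxy)-3-[(4-methoxybenzyl)oxy]propan-2-yl (3R)-5-(9-borabicyclo[3.3.1]nonan-9-yl)-3-methylpentanoate F5.
- B-alkyl Suzuki–Miyaura coupling with 16 (PdCl2(dppf), AsPh3, Cs2CO3, DMF/THF/H2O, rt to 50 °C) returns to the route at 28.

Step 4. Proton exchange between the product ketone and the enolate may cause polyalkylation and leave the iodide unconsumed. The fallback replaces the ketone enolate by a metallated hydrazone and sets out from 8.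
- Condensation with N,N-dimethylhydrazine gives pentan-3-one N,N-dimethylhydrazone F6.
- Deprotonation with LiN(i-Pr)2 (THF, 0 °C) gives the lithium aza-enolate F7.
- Alkylation with 7 gives 10-(1,3-dioxolan-2-yl)-4,8,8-trimethyldec-9-en-3-one N,N-dimethylhydrazone F8.
- Aqueous oxalic acid in THF should cleave the hydrazone and the dioxolane together, so the route is rejoined at 11 without passing through 10.

Further compounds
F1 | step 6 | rac-(4aR,8aR)-2,5,5,8a-tetramethyl-4a,5,6,7,8,8a-hexahydronaphthalen-1(4H)-one (racemate, both enantiomers written) | O=C1C(C)=CC[C@@H]2C(C)(C)CCC[C@@]12C.O=C1C(C)=CC[C@H]2C(C)(C)CCC[C@]12C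
F2 | step 14 | (3S)-3-methyl-5-(phenylselanyl)pentanoic acid | OC(=O)C[C@H](C)CC[Se]c1ccccc1
F3 | step 14 | (3S)-3-methylpent-4-enoic acid | OC(=O)C[C@H](C)C=C
F4 | step 14 | (2S)-1-(acetyloxy)-3-[(4-methoxybenzyl)oxy]propan-2-yl (3S)-3-methylpent-4-enoate | CC(=O)OC[C@H](COCc1ccc(OC)cc1)OC(=O)C[C@H](C)C=C
F5 | step 14 | (2S)-1-(acetyloxy)-3-[(4-methoxybenzyl)oxy]propan-2-yl (3R)-5-(9-borabicyclo[3.3.1]nonan-9-yl)-3-methylpentanoate | CC(=O)OC[C@H](COCc1ccc(OC)cc1)OC(=O)C[C@H](C)CCB1C2CCCC1CCC2
F6 | step 4 | pentan-3-one N,N-dimethylhydrazone | CCC(CC)=NN(C)C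
F7 | step 4 | lithium aza-enolate of pentan-3-one N,N-dimethylhydrazone | [Li+].CC=C(CC)[N-]N(C)C
F8 | step 4 | 10-(1,3-dioxolan-2-yl)-4,8,8-trimethyldec-9-en-3-one N,N-dimethylhydrazone | CCC(=NN(C)C)C(C)CCCC(C)(C)C=CC1OCCO1
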